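**Retrosynthetic overview**

1. The target is read as robinetinidol-(4β→6)-gallocatechin. The eleven benzyl ethers are removed last by hydrogenolysis; before that, the C4 carbonyl of the lower unit, a temporary activating group, is taken out (NaBH4, then Et3SiH/CF3CO2H).
2. Key disconnection: ring C of the lower unit is cut at O1–C8a and C2–C3. In the forward sense a fluoride-relay aldol–SNAr annulation joins the silyl enol ether of an ortho-fluoroaryl benzyloxymethyl ketone to 3,4,5-tris(benzyloxy)benzaldehyde, closing ring C and bringing in ring B.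
3. Enabling feature: in ring A of the lower unit, C8a is ortho to C4a, which carries C4, so a carbonyl at C4 both acidifies C3 and activates a C8a–F bond. The interflavan carbon C6 lies para to C8a, between the equivalent oxygenated carbons C5 and C7, so ring A can enter as a locally symmetric 2,6-dioxygenated 4-fluorophenyl unit and only the 4→6 isomer can form.
4. The interflavan bond C4(upper)–C6(lower) is made earlier by silicon-tethered delivery of that aryl group from O3 to C4 of a flavan-3,4-diol derivative obtained from (+)-dihydrorobinetin (chiral pool for upper C2 and C3); the tether fixes the 3,4-cis geometry.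
5. Ring order: upper rings A, C and B come with the starting material; lower ring A is attached next; lower ring C is closed last, carrying lower ring B.

Key step: step 11

Assumption: commercial (+)-dihydrorobinetin is taken as the natural (2R,3R) enantiomer, the target has a 2,3-trans-3,4-cis (2R,3S,4R) upper unit and a (2R,3S) lower unit, and the sense of induction of the cinchona catalyst in step 11 is a design assumption.

**Route**

Step 1
Reactants: 1 5-fluororesorcinol
Product: 2 5-fluoro-2-iodobenzene-1,3-diol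
Conditions: I2, NaHCO3, H2O, 0 °C to rt
Reagents that add atoms: iodine, II
Why: Electrophilic aromatic iodination under weakly basic aqueous conditions, which for resorcinols goes to the carbon between the two hydroxyl groups, should place iodine on the later interflavan carbon.

Step 2
Reactants: 2 5-fluoro-2-iodobenzene-1,3-diol
Product: 3 1,3-bis(benzyloxy)-5-fluoro-2-iodobenzene
Conditions: BnBr, K2CO3, DMF, rt
Reagents that add atoms: benzyl bromide, BrCc1ccccc1
Why: Williamson ether synthesis of both phenols with a weak base should proceed without touching the aryl iodide or fluoride.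

Step 3
Reactants: 3 1,3-bis(benzyloxy)-5-fluoro-2-iodobenzene
Product: 4 1,3-bis(benzyloxy)-4-bromo-5-fluoro-2-iodobenzene
Conditions: N-bromosuccinimide (1.0 equiv), MeCN, 0 °C to rt
Reagents that add atoms: N-bromosuccinimide, O=C1CCC(=O)N1Br
Why: Electrophilic aromatic bromination should occur at the only type of free position (ortho to fluorine and ortho/para to the benzyloxy groups; the two such carbons are equivalent), giving the handle for the later acyl group.

Step 4
Reactants: 5 (+)-dihydrorobinetin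
Product: 6 (2R,3R)-7-(benzyloxy)-3-hydroxy-2-[3,4,5-tris(benzyloxy)phenyl]chroman-4-one
Conditions: BnBr (4.4 equiv), K2CO3, DMF, rt
Reagents that add atoms: benzyl bromide, BrCc1ccccc1
Why: Williamson ether synthesis with a weak base should benzylate the four phenols selectively over the secondary alcohol and leave the trans C2/C3 stereocentres of the starting material untouched.

Step 5
Reactants: 6 (2R,3R)-7-(benzyloxy)-3-hydroxy-2-[3,4,5-tris(benzyloxy)phenyl]chroman-4-one
Product: 8 (2R,3S)-7-(benzyloxy)-4-methoxy-2-[3,4,5-tris(benzyloxy)phenyl]chroman-3-ol (C4 epimers), via flavan-3,4-diol 7 (not isolated)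
Conditions: NaBH4, THF/MeOH, 0 °C; then camphor-10-sulfonic acid (to pH 3), MeOH, rt
Reagents that add atoms: methanol, CO
Why: Hydride reduction of the aryl ketone followed by acid-catalysed SN1 methanolysis of the benzylic 4-hydroxyl (cation stabilised by O1 and the 7-benzyloxy group) should give the 4-methyl ether with the 3-hydroxyl free; the C4 configuration does not matter because C4 is ionised again in step 7.

Step 6
Reactants: 4 1,3-bis(benzyloxy)-4-bromo-5-fluoro-2-iodobenzene; 8 (2R,3S)-7-(benzyloxy)-4-methoxy-2-[3,4,5-tris(benzyloxy)phenyl]chroman-3-ol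
Product: 11 3-O-[aryl(dimethyl)silyl] ether of 8 (aryl = 2,6-bis(benzyloxy)-3-bromo-4-fluorophenyl), via aryl Grignard reagent 9 (not isolated), via aryl(chloro)dimethylsilane 10 (not isolated)
Conditions: 4, i-PrMgCl·LiCl, THF, −20 °C; Me2SiCl2 (excess), −20 °C to rt, volatiles removed; then 8, imidazole, 4-(dimethylamino)pyridine (cat.), CH2Cl2/DMF, rt
Reagents that add atoms: dichlorodimethylsilane, C[Si](C)(Cl)Cl
Why: Selective iodine–magnesium exchange (the bromide is not exchanged at this temperature), silylation of the aryl Grignard reagent with excess Me2SiCl2 and imidazole-promoted O-silylation of the only free hydroxyl of 8 should assemble the temporary silicon tether without affecting any stereocentre.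

Step 7
Reactants: 11 3-O-[aryl(dimethyl)silyl] ether of 8
Product: 13 (2R,3S,4R)-4-[2,6-bis(benzyloxy)-3-bromo-4-fluorophenyl]-7-(benzyloxy)-2-[3,4,5-tris(benzyloxy)phenyl]chroman-3-ol, via 3-O-[methoxy(dimethyl)silyl] ether 12 (not isolated)
Conditions: Me3SiOTf (0.3 equiv), 2,6-di-tert-butylpyridine (0.3 equiv), CH2Cl2 (high dilution), −78 to −30 °C; then K2CO3, MeOH, rt
Reagents that add atoms: none
Why: Proposed new method: Me3SiOTf ionises the 4-methoxy group to the benzylic C4 cation, the silicon-bound aryl carbon (activated by its two ortho benzyloxy groups and by the beta-silicon effect) attacks it through a five-membered cyclic transition state that can only reach the face carrying O3, and loss of silicon from the ipso carbon (the methoxy group ends on silicon) followed by methanolysis of the Si–O bond should give the 4-arylflavan-3-ol with the aryl group cis to the 3-hydroxyl (4R); the closest known reaction types are the ipso-substitution of arylsilanes by carbocations and the intramolecular aryl delivery from 2-O-arylsilyl groups to glycosyl cations that gives 1,2-cis C-aryl glycosides.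

Step 8
Reactants: 13 (2R,3S,4R)-4-[2,6-bis(benzyloxy)-3-bromo-4-fluorophenyl]-7-(benzyloxy)-2-[3,4,5-tris(benzyloxy)phenyl]chroman-3-ol
Product: 14 (2R,3S,4R)-3,7-bis(benzyloxy)-4-[2,6-bis(benzyloxy)-3-bromo-4-fluorophenyl]-2-[3,4,5-tris(benzyloxy)phenyl]chromane
Conditions: NaH, BnBr, Bu4NI (cat.), DMF, 0 °C to rt
Reagents that add atoms: benzyl bromide, BrCc1ccccc1
Why: Williamson ether synthesis of the secondary alcohol through its sodium alkoxide should cap O3 as a benzyl ether that survives the organolithium, fluoride and hydride steps and is removed in the final hydrogenolysis.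

Step 9
Reactants: 14 (2R,3S,4R)-3,7-bis(benzyloxy)-4-[2,6-bis(benzyloxy)-3-bromo-4-fluorophenyl]-2-[3,4,5-tris(benzyloxy)phenyl]chromane; 15 2-(benzyloxy)-N-methoxy-N-methylacetamide
Product: 17 2-(benzyloxy)-1-{2,4-bis(benzyloxy)-6-fluoro-3-[(2R,3S,4R)-3,7-bis(benzyloxy)-2-[3,4,5-tris(benzyloxy)phenyl]chroman-4-yl]phenyl}ethan-1-one, via ortho-fluoroaryllithium 16 (not isolated)
Conditions: n-BuLi, THF, −78 °C; then 15, −78 to −40 °C; aq. NH4Cl
Reagents that add atoms: none
Why: Bromine–lithium exchange at −78 °C (faster than deprotonation or loss of LiF) followed by acylation with a Weinreb amide, whose chelated tetrahedral intermediate prevents over-addition, should install the benzyloxyacetyl group ortho to fluorine (Weinreb ketone synthesis).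

Step 10
Reactants: 17 aryl benzyloxymethyl ketone
Product: 18 (Z)-trimethylsilyl enol ether of 17
Conditions: Me3SiOTf, Et3N, CH2Cl2, 0 °C
Reagents that add atoms: trimethylsilyl trifluoromethanesulfonate, C[Si](C)(C)OS(=O)(=O)C(F)(F)F
Why: Soft enolisation with Me3SiOTf/Et3N should convert the ketone into its trimethylsilyl enol ether, expected mainly as the Z isomer with the two oxygen substituents cis.

Step 11
Reactants: 18 (Z)-trimethylsilyl enol ether of 17; 19 3,4,5-tris(benzyloxy)benzaldehyde
Product: 22 (2R,3R)-3,5,7-tris(benzyloxy)-6-[(2R,3S,4R)-3,7-bis(benzyloxy)-2-[3,4,5-tris(benzyloxy)phenyl]chroman-4-yl]-2-[3,4,5-tris(benzyloxy)phenyl]chroman-4-one, via ammonium enolate 20 (not isolated), via ammonium aldolate 21 (not isolated)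
Conditions: 19 (1.5 equiv), N-benzylcinchonidinium fluoride (10 mol %, dried), THF/toluene, 4 Å molecular sieves, −40 to 0 °C
Reagents that add atoms: none
Why: Proposed new method: the chiral ammonium fluoride desilylates enol ether 18 to the ion-paired enolate 20 (Me3SiF is lost), which adds reversibly to aldehyde 19 (new C2–C3 bond) to give aldolate 21, and the alkoxide oxygen then displaces the fluoride at C8a of the ortho-acyl ring (new O1–C8a bond), so that the fluoride leaving the arene re-enters as the desilylating catalyst and no achiral base or counter-cation is present at any stage. The closest known reaction types are the Mukaiyama aldol addition of ketone silyl enol ethers to aromatic aldehydes catalysed by cinchona-derived quaternary ammonium fluorides, the fluoride-catalysed SNAr etherification of silyl ethers with carbonyl-activated aryl fluorides, and base-mediated aldol–SNAr routes to chroman-4-ones. Ring C of the lower unit closes by a 6-endo-trig addition of the alkoxide to the C8a=C4a bond of the vinylogous acyl fluoride followed by loss of fluoride (intramolecular SNAr through a Meisenheimer anion stabilised by the C4 carbonyl). C2 is controlled by the chiral cation: the aldolates interconvert by retro-aldol, and the one formed on the Si face of the aldehyde inside the ion pair should cyclise fastest, giving 2R; C3 is under thermodynamic control, because the cyclised ketone epimerises through its ammonium enolate to the 2,3-trans isomer with both substituents equatorial (3R at the ketone level, 3S once the carbonyl is removed). The step needs site selectivity on ring A and O-selectivity in the closure: ring A carries a single fluorine, on the carbon para to the interflavan carbon C6, so only the 4→6 connectivity can form, the ortho carbonyl activates exactly that C–F bond, and the 3-O-benzyl group blocks the competing five-membered closure to a benzofuranone.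

Step 12
Reactants: 22 lower-unit chroman-4-one
Product: 23 corresponding lower-unit chroman-4-ol (2R,3S; C4 epimers)
Conditions: NaBH4, THF/MeOH, 0 °C
Reagents that add atoms: none
Why: Hydride reduction of the flavanone carbonyl should give the flavan-4-ol; the new C4 stereocentre does not matter because it is removed in step 13.

Step 13
Reactants: 23 lower-unit chroman-4-ol
Product: 24 undeca-O-benzyl robinetinidol-(4β→6)-gallocatechin
Conditions: Et3SiH, CF3CO2H, CH2Cl2, −40 to 0 °C
Reagents that add atoms: none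
Why: Ionic hydrogenation: acid ionises the 4-hydroxyl to a benzylic cation stabilised by the 5- and 7-benzyloxy groups and Et3SiH delivers hydride, converting C4 to CH2 without touching C2 or C3 of either unit.

Step 14
Reactants: 24 undeca-O-benzyl robinetinidol-(4β→6)-gallocatechin
Product: 25 robinetinidol-(4β→6)-gallocatechin (target)
Conditions: H2 (1 atm), Pd(OH)2/C, THF/MeOH/H2O, rt
Reagents that add atoms: none
Why: Catalytic hydrogenolysis of the eleven benzyl ethers under neutral conditions should release the free polyphenol without cleaving the interflavan bond or the C2–O1 bonds.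

**Compound list**

1 | 5-fluororesorcinol (5-fluorobenzene-1,3-diol) | Oc1cc(O)cc(F)c1 | starting material
2 | 5-fluoro-2-iodobenzene-1,3-diol | Oc1cc(F)cc(O)c1I | intermediate
3 | 1,3-bis(benzyloxy)-5-fluoro-2-iodobenzene | Fc1cc(OCc2ccccc2)c(I)c(OCc2ccccc2)c1 | intermediate
4 | 1,3-bis(benzyloxy)-4-bromo-5-fluoro-2-iodobenzene | Fc1cc(OCc2ccccc2)c(I)c(OCc2ccccc2)c1Br | intermediate
5 | (+)-dihydrorobinetin, (2R,3R)-3,7-dihydroxy-2-(3,4,5-trihydroxyphenyl)chroman-4-one | Oc1ccc2c(c1)O[C@H](c1cc(O)c(O)c(O)c1)[C@@H](O)C2=O | starting material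
6 | (2R,3R)-7-(benzyloxy)-3-hydroxy-2-[3,4,5-tris(benzyloxy)phenyl]chroman-4-one | O(Cc3ccccc3)c1ccc2c(c1)O[C@H](c1cc(OCc3ccccc3)c(OCc3ccccc3)c(OCc3ccccc3)c1)[C@@H](O)C2=O | intermediate
7 | (2R,3S)-7-(benzyloxy)-2-[3,4,5-tris(benzyloxy)phenyl]chromane-3,4-diol, C4 epimers (not isolated) | O(Cc3ccccc3)c1ccc2c(c1)O[C@H](c1cc(OCc3ccccc3)c(OCc3ccccc3)c(OCc3ccccc3)c1)[C@@H](O)C2O | intermediate
8 | (2R,3S)-7-(benzyloxy)-4-methoxy-2-[3,4,5-tris(benzyloxy)phenyl]chroman-3-ol, C4 epimers | O(Cc3ccccc3)c1ccc2c(c1)O[C@H](c1cc(OCc3ccccc3)c(OCc3ccccc3)c(OCc3ccccc3)c1)[C@@H](O)C2OC | intermediate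
9 | [2,6-bis(benzyloxy)-3-bromo-4-fluorophenyl]magnesium chloride (not isolated) | Fc1cc(OCc2ccccc2)c([Mg]Cl)c(OCc2ccccc2)c1Br | intermediate
10 | [2,6-bis(benzyloxy)-3-bromo-4-fluorophenyl]chlorodimethylsilane (not isolated) | Fc1cc(OCc2ccccc2)c([Si](C)(C)Cl)c(OCc2ccccc2)c1Br | intermediate
11 | (2R,3S)-3-{[2,6-bis(benzyloxy)-3-bromo-4-fluorophenyl]dimethylsilyloxy}-7-(benzyloxy)-4-methoxy-2-[3,4,5-tris(benzyloxy)phenyl]chromane, C4 epimers | O(Cc3ccccc3)c1ccc2c(c1)O[C@H](c1cc(OCc3ccccc3)c(OCc3ccccc3)c(OCc3ccccc3)c1)[C@@H](O[Si](C)(C)c1c(OCc3ccccc3)cc(F)c(Br)c1OCc3ccccc3)C2OC | intermediate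
12 | (2R,3S,4R)-4-[2,6-bis(benzyloxy)-3-bromo-4-fluorophenyl]-7-(benzyloxy)-3-[methoxy(dimethyl)silyloxy]-2-[3,4,5-tris(benzyloxy)phenyl]chromane (not isolated) | O(Cc3ccccc3)c1ccc2c(c1)O[C@H](c1cc(OCc3ccccc3)c(OCc3ccccc3)c(OCc3ccccc3)c1)[C@@H](O[Si](C)(C)OC)[C@H]2c1c(OCc3ccccc3)cc(F)c(Br)c1OCc3ccccc3 | intermediate
13 | (2R,3S,4R)-4-[2,6-bis(benzyloxy)-3-bromo-4-fluorophenyl]-7-(benzyloxy)-2-[3,4,5-tris(benzyloxy)phenyl]chroman-3-ol (2,3-trans-3,4-cis) | O(Cc3ccccc3)c1ccc2c(c1)O[C@H](c1cc(OCc3ccccc3)c(OCc3ccccc3)c(OCc3ccccc3)c1)[C@@H](O)[C@H]2c1c(OCc3ccccc3)cc(F)c(Br)c1OCc3ccccc3 | intermediate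
14 | (2R,3S,4R)-3,7-bis(benzyloxy)-4-[2,6-bis(benzyloxy)-3-bromo-4-fluorophenyl]-2-[3,4,5-tris(benzyloxy)phenyl]chromane | O(Cc3ccccc3)c1ccc2c(c1)O[C@H](c1cc(OCc3ccccc3)c(OCc3ccccc3)c(OCc3ccccc3)c1)[C@@H](OCc3ccccc3)[C@H]2c1c(OCc3ccccc3)cc(F)c(Br)c1OCc3ccccc3 | intermediate
15 | 2-(benzyloxy)-N-methoxy-N-methylacetamide | CON(C)C(=O)COCc1ccccc1 | starting material
16 | ortho-fluoroaryllithium from 14, lithium in place of bromine (not isolated) | O(Cc3ccccc3)c1ccc2c(c1)O[C@H](c1cc(OCc3ccccc3)c(OCc3ccccc3)c(OCc3ccccc3)c1)[C@@H](OCc3ccccc3)[C@H]2c1c(OCc3ccccc3)cc(F)c([Li])c1OCc3ccccc3 | intermediate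
17 | 2-(benzyloxy)-1-{2,4-bis(benzyloxy)-6-fluoro-3-[(2R,3S,4R)-3,7-bis(benzyloxy)-2-[3,4,5-tris(benzyloxy)phenyl]chroman-4-yl]phenyl}ethan-1-one | O(Cc3ccccc3)c1ccc2c(c1)O[C@H](c1cc(OCc3ccccc3)c(OCc3ccccc3)c(OCc3ccccc3)c1)[C@@H](OCc3ccccc3)[C@H]2c1c(OCc3ccccc3)cc(F)c(C(=O)COCc3ccccc3)c1OCc3ccccc3 | intermediate
18 | (Z)-trimethylsilyl enol ether of 17 | O(Cc3ccccc3)c1ccc2c(c1)O[C@H](c1cc(OCc3ccccc3)c(OCc3ccccc3)c(OCc3ccccc3)c1)[C@@H](OCc3ccccc3)[C@H]2c1c(OCc3ccccc3)cc(F)c(/C(O[Si](C)(C)C)=C/OCc3ccccc3)c1OCc3ccccc3 | intermediate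
19 | 3,4,5-tris(benzyloxy)benzaldehyde | O=Cc1cc(OCc2ccccc2)c(OCc2ccccc2)c(OCc2ccccc2)c1 | starting material
20 | enolate of 17, anion shown, paired with the N-benzylcinchonidinium cation (not isolated) | O(Cc3ccccc3)c1ccc2c(c1)O[C@H](c1cc(OCc3ccccc3)c(OCc3ccccc3)c(OCc3ccccc3)c1)[C@@H](OCc3ccccc3)[C@H]2c1c(OCc3ccccc3)cc(F)c(/C([O-])=C/OCc3ccccc3)c1OCc3ccccc3 | intermediate
21 | anti-aldolate from 20 and 19, productive (2R,3R) isomer, anion shown, paired with the N-benzylcinchonidinium cation (not isolated) | O(Cc3ccccc3)c1ccc2c(c1)O[C@H](c1cc(OCc3ccccc3)c(OCc3ccccc3)c(OCc3ccccc3)c1)[C@@H](OCc3ccccc3)[C@H]2c1c(OCc3ccccc3)cc(F)c(c1OCc3ccccc3)C(=O)[C@H](OCc3ccccc3)[C@@H](c1cc(OCc3ccccc3)c(OCc3ccccc3)c(OCc3ccccc3)c1)[O-] | intermediate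
22 | (2R,3R)-3,5,7-tris(benzyloxy)-6-[(2R,3S,4R)-3,7-bis(benzyloxy)-2-[3,4,5-tris(benzyloxy)phenyl]chroman-4-yl]-2-[3,4,5-tris(benzyloxy)phenyl]chroman-4-one | O(Cc3ccccc3)c1ccc2c(c1)O[C@H](c1cc(OCc3ccccc3)c(OCc3ccccc3)c(OCc3ccccc3)c1)[C@@H](OCc3ccccc3)[C@H]2c1c(OCc3ccccc3)cc2c(c1OCc3ccccc3)C(=O)[C@H](OCc3ccccc3)[C@@H](c1cc(OCc3ccccc3)c(OCc3ccccc3)c(OCc3ccccc3)c1)O2 | intermediate
23 | (2R,3S)-3,5,7-tris(benzyloxy)-6-[(2R,3S,4R)-3,7-bis(benzyloxy)-2-[3,4,5-tris(benzyloxy)phenyl]chroman-4-yl]-2-[3,4,5-tris(benzyloxy)phenyl]chroman-4-ol, C4 epimers | O(Cc3ccccc3)c1ccc2c(c1)O[C@H](c1cc(OCc3ccccc3)c(OCc3ccccc3)c(OCc3ccccc3)c1)[C@@H](OCc3ccccc3)[C@H]2c1c(OCc3ccccc3)cc2c(c1OCc3ccccc3)C(O)[C@H](OCc3ccccc3)[C@@H](c1cc(OCc3ccccc3)c(OCc3ccccc3)c(OCc3ccccc3)c1)O2 | intermediate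
24 | undeca-O-benzyl robinetinidol-(4β→6)-gallocatechin, upper unit (2R,3S,4R), lower unit (2R,3S) | O(Cc3ccccc3)c1ccc2c(c1)O[C@H](c1cc(OCc3ccccc3)c(OCc3ccccc3)c(OCc3ccccc3)c1)[C@@H](OCc3ccccc3)[C@H]2c1c(OCc3ccccc3)cc2c(c1OCc3ccccc3)C[C@H](OCc3ccccc3)[C@@H](c1cc(OCc3ccccc3)c(OCc3ccccc3)c(OCc3ccccc3)c1)O2 | intermediate
25 | robinetinidol-(4β→6)-gallocatechin (CNP0311915.3) | Oc1ccc2c(c1)O[C@H](c1cc(O)c(O)c(O)c1)[C@@H](O)[C@H]2c1c(O)cc2c(c1O)C[C@H](O)[C@@H](c1cc(O)c(O)c(O)c1)O2 | target

**Summary**

Total step count: 14.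
Longest linear sequence: 12 steps (steps 1–3 and 6–14, from 5-fluororesorcinol).

Steps most likely to fail:

1. Step 11. The chiral ion pair may give poor or reversed facial selectivity at C2, retro-aldol may outrun ring closure at low temperature, and prolonged contact with the basic catalyst may reopen ring C and erode the C2 configuration. The fallback sets out from ketone 17. Its lithium enolate (LiN(SiMe3)2, THF, −78 °C) is added to aldehyde 19 to give the aldol adduct F1 as a mixture at the two new carbons. Cs2CO3 in DMF at rt then closes ring C by intramolecular SNAr and equilibrates C3 to the trans series. Because the upper unit is a single enantiomer, the two 2,3-trans products are diastereomers, and the (2R,3R) isomer is separated by chromatography; the fallback comes back to the route at compound 22.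

2. Step 7. Ring closure at the crowded silicon-bearing carbon may be slower than intermolecular capture of the C4 cation (self-condensation) or protodesilylation of the arylsilane, so that the tether is lost before the aryl group is delivered.

3. Step 9. The ortho-fluoroaryllithium may lose LiF (aryne formation) or be quenched by benzylic protons before it is acylated. The fallback sets out from bromide 14. Aminocarbonylation catalysed by Pd(OAc)2 with Xantphos (CO 1 atm, N,O-dimethylhydroxylamine hydrochloride, Na2CO3, toluene, 80 °C) gives the aryl Weinreb amide F2. (Benzyloxy)methyllithium, generated from tributyl[(benzyloxy)methyl]stannane and n-BuLi at −78 °C, is then added to F2, and the fallback comes back to the route at compound 17.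

**Further compounds**

F1 | step 11 | aldol adduct of 17 and 19, 2-(benzyloxy)-3-hydroxy-3-[3,4,5-tris(benzyloxy)phenyl]propan-1-one bearing the aryl group of 17, mixture at the two new carbons | O(Cc3ccccc3)c1ccc2c(c1)O[C@H](c1cc(OCc3ccccc3)c(OCc3ccccc3)c(OCc3ccccc3)c1)[C@@H](OCc3ccccc3)[C@H]2c1c(OCc3ccccc3)cc(F)c(c1OCc3ccccc3)C(=O)C(OCc3ccccc3)C(O)c1cc(OCc3ccccc3)c(OCc3ccccc3)c(OCc3ccccc3)c1
F2 | step 9 | 2,4-bis(benzyloxy)-6-fluoro-N-methoxy-N-methyl-3-[(2R,3S,4R)-3,7-bis(benzyloxy)-2-[3,4,5-tris(benzyloxy)phenyl]chroman-4-yl]benzamide | O(Cc3ccccc3)c1ccc2c(c1)O[C@H](c1cc(OCc3ccccc3)c(OCc3ccccc3)c(OCc3ccccc3)c1)[C@@H](OCc3ccccc3)[C@H]2c1c(OCc3ccccc3)cc(F)c(C(=O)N(C)OC)c1OCc3ccccc3
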